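## The problem

The target is an elemane-type lactone: a cyclohexane (C5–C10) in which every ring carbon is substituted, with an α-methyl-γ-butyrolactone (C11, C12) fused cis across C7–C8, an isobutyrate at C6, a free hydroxyl at C9, methyl and vinyl on the quaternary C10, and a 2-substituted acrolein (C4) at C5. Six contiguous ring stereocentres and C11 have to be set; taking β as the face of the C10 methyl group, the C5 arm, the C6 oxygen, the C7–C11 bond and the C8 oxygen are all β, while the C9 hydroxyl and the vinyl group are α. C10, C9 and C5 form a triad (vinyl cis to the C9 oxygen, trans to the C5 arm) that no later step can correct, so it must be made in one stroke. Once in place it can steer the rest: in the chair that keeps the C10 methyl and the C9 oxygen equatorial, the oxygens at C6 and C8 are equatorial too (reachable by equilibration next to a C7 carbonyl), the axial C5 arm covers the β face of C7, and the cis ring fusion offers a convex face at C11 for the methyl group. The groups that will not stand rough treatment are the α-methylene aldehyde (no enolates, ylides or hydrides once it exists), the two terminal alkenes (no catalytic hydrogenation once they exist), the C9 oxygen while it is β to a C7 carbonyl (elimination), and the C6 oxygen, which as a free hydroxyl cis to the lactone can capture C12. The feature that makes the key step possible is the substitution around C10: a methyl group and a vinyl group derivable from formyl, flanked by the C9 oxygen cis to that vinyl and by the C5 carbon arm trans to it, with C7, para to C10, at carbonyl oxidation level. This is the imprint of an (E)-α-methyl enal that has added endo to a 1-alkoxy-3-silyloxybutadiene.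

## Retrosynthesis

**25 ⇒ 24 ⇒ 22 (no skeletal bond cut).** The C9 hydroxyl of 25 is released last from the 4-methoxybenzyl ether 24, and the enal of 24 is taken back to the isopropenyl group of 22 by allylic C–H oxidation. Carrying the acrolein unit through the route is excluded because every earlier step uses an enolate, an ylide or a hydride. The forward oxidation must choose the methyl group of the 1,1-disubstituted alkene over the tertiary C5–H; the vinyl group has no allylic hydrogen.

**22 ⇒ 20 ⇒ 19 (C11–CH3, then C7–H and C11–H).** The lactone methyl is removed to give 20, and 20 is traced to the butenolide 19. Bringing the methyl in with the olefination reagent would give a tetrasubstituted alkene that cannot be reduced selectively beside two terminal alkenes, and syn addition of hydrogen would put the methyl on the wrong face. Alkylating the enolate of the cis-fused lactone on its convex face gives the required C11 epimer directly. The forward steps need hydride at C7 from the α face and an enolate that leaves the isobutyrate alone.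

**19 ⇒ 17 (C7=C11 and O8–C12).** Both bonds of the lactone are cut at once, leading to the α-hydroxy ketone 17 and a two-carbon ketenylidene ylide. An intermolecular olefination of this hindered ketone would raise a geometry problem, and an aldol–dehydration sequence would cost more steps. The forward reaction must be neutral enough to keep C8 and the α-acyloxy ketone intact.

**17 ⇒ 16 ⇒ 15 ⇒ 14 ⇒ 12 (C6–O).** The C6 ester is traced through its epimer 15 and the ketol 14 to the ketone 12, using the C7 carbonyl to functionalise C6. Oxidising C6 after the butenolide exists is not viable (deprotonation at C8 wins), and a C6 ketone next to the finished lactone would be a β-acyloxy ketone. The ester is put on before the lactone so that no free C6 hydroxyl ever faces C12. The configuration at C6 (and C8) is left to equilibration, which should favour the all-equatorial oxygen array.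

**12 ⇒ 10 (C8–O).** The C8 oxygen comes from Rubottom oxidation of the silyl enol ether 10. The silyl group shifts to the new oxygen, so the group that activated the diene becomes the C8 protecting group at no cost in steps.

**10 ⇒ 9 ⇒ 7 ⇒ 6 (the two C=CH2 bonds).** Isopropenyl is cut to the methyl ketone 9, which comes from the ester 7 through the amide 8; vinyl is cut to the formyl group of 6. These two carbonyls are exactly the activating groups of a dienophile, and they are converted while the C7 carbonyl is still masked as the silyl enol ether.

**6 ⇒ 4 + 5 (C5–C6 and C9–C10).** The Diels–Alder cut removes the ring and three stereocentres and leaves two achiral partners: the diene 4 and the purchasable enal ester 5. The forward reaction must deliver regiochemistry (formyl, not ester, directs), endo formyl and one enantioface. The first two are known for the thermal reaction of this diene class; the third is asked of a chiral diol and is backed by a resolution.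

**4 ⇒ 3 ⇒ 1 + 2.** The diene is the silyl enol ether of the enone 3, which comes from 1 and 2 by alkoxy exchange.

## Roads not taken

**Alternative 1:** The cut is C6–C7. An open-chain aldehyde carrying the butenolide (A2) would be reduced by SmI2 to a ketyl that adds 6-exo to C7 of the butenolide, and the samarium enolate would be protonated at C11 to give A1.
- Merits: the most congested bond is made last, with the lactone already present. A1 is only an acylation, an allylic oxidation and a desilylation from the target, which is a shorter endgame than the chosen one.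
- Weak points: A2 already contains C5, the quaternary C10, C9 and C8 as contiguous stereocentres that must be built in an open chain with no ring to relay them. Its aldehyde is α-branched and β,γ-unsaturated, so it is prone to epimerisation and conjugation. The ketyl oxygen usually prefers to lie anti to the acceptor chain, whereas the target needs the C6 oxygen cis to C7–C11. Protonation of the enolate on the open convex face would put the C11 methyl on the concave face, so C11 would need equilibration.
- Comparison: in endgame length this road is better. The chosen plan sets against it that its ring-forming step starts from two small achiral molecules and fixes the C5/C9/C10 triad at once.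

**Alternative 2:** The cuts are C5–C10 and C7=C8. Under a diarylprolinol silyl ether catalyst, the keto ester A4 would add through C10 to the enal A5 (iminium activation), and the methyl ketone carbon would condense with the aldehyde to give the cyclohexenone A3.
- Merits: this catalysis is well established and should give high enantioselectivity at C5 from cheap materials. On absolute control it stands on firmer ground than the chosen key step.
- Weak points: the catalyst controls C5 only; the quaternary C10 is set by the face of an α-substituted keto ester and need not follow. A3 carries a ketone at C9 and an enone at C7–C8, so C7 could take a carbon by conjugate addition, but C6 is left as an unactivated methylene with no handle for oxygen. The C10 ester would still have to be taken down to vinyl beside a second ester.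
- Comparison: the chosen plan sets against the better enantiocontrol that the cycloaddition delivers the C9 oxygen with the right relative configuration and a C7 carbonyl that activates both C6 and C8.

**Alternative 3:** The cut is C8=C9. The triene A7, with two vinyl groups on C10, would be closed by Mo(N-2,6-i-Pr2C6H3)(CHCMe2Ph)(3,3'-di-tert-butyl-5,5',6,6'-tetramethylbiphenyl-2,2'-diolate), which engages one vinyl group with the C7 vinyl and so makes C10 stereogenic in A6.
- Merits: closure of a cyclohexene by metathesis is dependable. C5, C6, C7 and C11 are set before the ring exists, so the late C6/C7 problems of the chosen route do not arise. An α-epoxide of A6 could be opened at C8 by the C12 carboxyl to give the 8β-lactone and 9α-hydroxyl together. In the endgame this road is the better one.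
- Weak points: A7 needs four contiguous open-chain stereocentres plus a bis-vinyl quaternary carbon. The choice between the two vinyl groups is a doubly diastereodifferentiating event with an air-sensitive catalyst, the remaining vinyl group can re-enter metathesis, and the epoxidation face is not assured. Exchanging the C6 ether for the ester would expose a free C6 hydroxyl next to the lactone.
- Comparison: the chosen plan sets against it three steps from commercial materials to the carbocycle and a thermodynamic handle on C6 and C8.

Key step: step 3

**Conventions and assumptions**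
- Locants C4–C12 are those used above; β is the face of the C10 methyl group, α the opposite face. Absolute configurations are those of the SMILES in the compound list.
- Assumption: the (R,R)-diol is written on the premise that it shields the enal face in the same sense as with 1-amino-3-silyloxybutadienes; if the sense is opposite, the (S,S)-diol is used and nothing else changes.
- Only step 3 carries the label "Proposed new method:"; all other steps use known reaction types.

## Route

Step 1
Reactants: 1 (E)-4-methoxybut-3-en-2-one; 2 4-methoxybenzyl alcohol
Product: 3 (E)-4-[(4-methoxybenzyl)oxy]but-3-en-2-one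
Conditions: PPTS (cat.), toluene, 80 °C, reduced pressure (MeOH distilled off)
Reagents that add atoms: none
Why: Acid-catalysed addition–elimination at the β-carbon of the enone (vinylogous transesterification); removal of methanol drives the exchange and the E isomer is the thermodynamic product.

Step 2
Reactants: 3 (E)-4-[(4-methoxybenzyl)oxy]but-3-en-2-one
Product: 4 (E)-1-[(4-methoxybenzyl)oxy]-3-(tert-butyldimethylsilyloxy)buta-1,3-diene
Conditions: TBSOTf, Et3N, Et2O, 0 °C
Reagents that add atoms: tert-butyldimethylsilyl trifluoromethanesulfonate, CC(C)(C)[Si](C)(C)OS(=O)(=O)C(F)(F)F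
Why: Soft enolisation of the methyl ketone (silyl triflate and amine) gives the 2-silyloxydiene without touching the E enol ether; the bulky silyl group makes the diene and its cycloadduct robust enough for the next four steps.

Step 3
Reactants: 4 (E)-1-[(4-methoxybenzyl)oxy]-3-(tert-butyldimethylsilyloxy)buta-1,3-diene; 5 ethyl (E)-3-methyl-4-oxobut-2-enoate
Product: 6 ethyl 2-formyl-3-[(4-methoxybenzyl)oxy]-2-methyl-5-(tert-butyldimethylsilyloxy)cyclohex-4-ene-1-carboxylate (5β-CO2Et; 9α-ether; 10α-CHO and 10β-CH3; C7=C8 silyl enol ether)
Conditions: (4R,5R)-2,2-dimethyl-α,α,α′,α′-tetra(1-naphthyl)-1,3-dioxolane-4,5-dimethanol (20 mol%), toluene, −40 °C; non-acidic work-up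
Reagents that add atoms: none
Why: Proposed new method: a chiral-diol (hydrogen-bond) catalysed Diels–Alder reaction of a 1-alkoxy-3-silyloxybutadiene with an α-methyl enal; the closest known reaction types are the uncatalysed thermal [4+2] cycloaddition of such dienes with α-methyl enals and the TADDOL-catalysed cycloaddition of 1-amino-3-silyloxybutadienes with α-substituted acroleins, and the reasoning is that the same single O–H···O=C hydrogen bond to the formyl oxygen should lower the LUMO of 5 and place a naphthyl group over one of its faces, while the second acceptor (the ester) makes 5 reactive enough at low temperature to offset the less electron-rich alkoxy diene. The cycloaddition is concerted but asynchronous and of normal electron demand: the nucleophilic CH2 terminus of 4 (future C6) bonds ahead to C5, the carbon β to formyl, and the alkoxy-bearing terminus (future C9) closes onto C10. The six-membered carbocycle is closed by this intermolecular suprafacial [4+2] union, which forms C5–C6 and C9–C10 and leaves the C7=C8 silyl enol ether. C9 and C10 are related by the endo position of the hydrogen-bonded formyl group, which places CHO cis to the C9 ether; C5 follows from the E geometry of 5, transferred suprafacially, so the ester is trans to CHO and cis to methyl. The absolute configuration of all three centres is decided by which face of the bound enal the diol leaves open. The step needs regioselectivity, endo selectivity and face selectivity: the first two are secured in the substrates, because formyl is the stronger and the activated acceptor and C5 is the less hindered terminus, whereas the third rests on the catalyst alone.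

Step 4
Reactants: 6 ethyl 2-formyl-3-[(4-methoxybenzyl)oxy]-2-methyl-5-(tert-butyldimethylsilyloxy)cyclohex-4-ene-1-carboxylate
Product: 7 ethyl 2-ethenyl-3-[(4-methoxybenzyl)oxy]-2-methyl-5-(tert-butyldimethylsilyloxy)cyclohex-4-ene-1-carboxylate (10α-vinyl; otherwise as 6)
Conditions: Ph3PCH3Br, KN(SiMe3)2, THF, 0 °C; then 6, −78 → 0 °C
Reagents that add atoms: methyltriphenylphosphonium bromide, C[P+](c1ccccc1)(c1ccccc1)c1ccccc1.[Br-]
Why: Wittig methylenation of a non-enolisable, α-quaternary aldehyde; the ester and the silyl enol ether are inert to the unstabilised ylide at low temperature and no stereocentre is touched.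

Step 5
Reactants: 7 ethyl 2-ethenyl-3-[(4-methoxybenzyl)oxy]-2-methyl-5-(tert-butyldimethylsilyloxy)cyclohex-4-ene-1-carboxylate
Product: 9 1-{2-ethenyl-3-[(4-methoxybenzyl)oxy]-2-methyl-5-(tert-butyldimethylsilyloxy)cyclohex-4-en-1-yl}ethan-1-one (5β-acetyl), via N-methoxy-N-methylamide 8 (not isolated)
Conditions: MeNH(OMe)·HCl, i-PrMgCl, THF, −20 → 0 °C; then MeMgBr, 0 °C → rt; aq. NH4Cl
Reagents that add atoms: methylmagnesium bromide, C[Mg]Br; N,O-dimethylhydroxylamine hydrochloride, CNOC.Cl (nitrogen and methoxy group of 8 only)
Why: Weinreb ketone synthesis run in one flask: the magnesium amide converts the hindered ester into the N-methoxy-N-methylamide, whose chelated tetrahedral adduct with MeMgBr releases the methyl ketone only on work-up, so no tertiary alcohol forms and C5 is not enolised. The silyl enol ether keeps the C7 carbonyl masked throughout.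

Step 6
Reactants: 9 1-{2-ethenyl-3-[(4-methoxybenzyl)oxy]-2-methyl-5-(tert-butyldimethylsilyloxy)cyclohex-4-en-1-yl}ethan-1-one
Product: 10 tert-butyl({4-ethenyl-3-[(4-methoxybenzyl)oxy]-4-methyl-5-(prop-1-en-2-yl)cyclohex-1-en-1-yl}oxy)dimethylsilane (5β-isopropenyl, 9α-ether, 10α-vinyl)
Conditions: Ph3PCH3Br (slight excess over base), KN(SiMe3)2, THF, 0 °C; then 9, −78 → 0 °C
Reagents that add atoms: methyltriphenylphosphonium bromide, C[P+](c1ccccc1)(c1ccccc1)c1ccccc1.[Br-]
Why: Wittig methylenation of the methyl ketone; the ylide is used without excess base and cold, so that the C5 hydrogen α to the ketone is not epimerised.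

Step 7
Reactants: 10 tert-butyl({4-ethenyl-3-[(4-methoxybenzyl)oxy]-4-methyl-5-(prop-1-en-2-yl)cyclohex-1-en-1-yl}oxy)dimethylsilane
Product: 12 2-(tert-butyldimethylsilyloxy)-4-ethenyl-3-[(4-methoxybenzyl)oxy]-4-methyl-5-(prop-1-en-2-yl)cyclohexan-1-one (C7 ketone; 8β-OSi trans to the 9α ether), via silyloxy oxirane 11 (not isolated)
Conditions: m-CPBA (1.05 equiv), NaHCO3, CH2Cl2, −20 → 0 °C
Reagents that add atoms: 3-chloroperoxybenzoic acid, OOC(=O)c1cccc(Cl)c1
Why: Rubottom oxidation: the electron-rich silyl enol ether is epoxidised far faster than the 1,1-disubstituted and monosubstituted alkenes, on the face anti to the allylic C9 ether, and the silyloxy oxirane opens with 1,4-silyl shift to the α-silyloxy ketone. The silyl group of the diene thus ends as the protecting group of the C8 oxygen; C8 is in any case equilibrated in step 10.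

Step 8
Reactants: 12 2-(tert-butyldimethylsilyloxy)-4-ethenyl-3-[(4-methoxybenzyl)oxy]-4-methyl-5-(prop-1-en-2-yl)cyclohexan-1-one
Product: 14 6α-hydroxy derivative of 12 (2-(tert-butyldimethylsilyloxy)-6-hydroxy-4-ethenyl-3-[(4-methoxybenzyl)oxy]-4-methyl-5-(prop-1-en-2-yl)cyclohexan-1-one; 6-OH trans to the C5 isopropenyl group), via potassium enolate 13 (not isolated)
Conditions: KN(SiMe3)2, THF, −78 °C; then 2-(phenylsulfonyl)-3-phenyloxaziridine, −78 °C; aq. NH4Cl
Reagents that add atoms: 2-(phenylsulfonyl)-3-phenyloxaziridine, O=S(=O)(N1OC1c1ccccc1)c1ccccc1
Why: Enolate hydroxylation with an N-sulfonyloxaziridine: kinetic deprotonation takes the C6 methylene, away from the silyloxy-bearing C8, and the oxidant is expected to add axially, anti to the neighbouring C5 isopropenyl group, giving the 6α alcohol. Either epimer is acceptable because C6 is equilibrated in step 10.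

Step 9
Reactants: 14 6α-hydroxy ketone
Product: 15 6α-isobutyrate of 14 (6α-(2-methylpropanoyloxy), 8β-OSi, C7 ketone)
Conditions: i-PrCOCl, pyridine, DMAP (cat.), CH2Cl2, 0 °C → rt
Reagents that add atoms: 2-methylpropanoyl chloride, CC(C)C(=O)Cl
Why: DMAP-catalysed acylation of the secondary ketol hydroxyl; installing the final ester now means that no free C6 hydroxyl will ever sit cis to the lactone carbonyl.

Step 10
Reactants: 15 6α-isobutyrate
Product: 16 6β-isobutyrate (C6 epimer of 15; 6β-ester, 8β-OSi and 9α-ether all equatorial)
Conditions: DBU (0.3 equiv), toluene, rt → 40 °C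
Reagents that add atoms: none
Why: Base-mediated epimerisation of an α-acyloxy ketone through its enolate: in the chair that keeps the C9 ether, the C8 silyloxy group and the C10 methyl equatorial, a 6β ester is equatorial whereas the 6α ester is axial and syn to the axial C10 vinyl group, so the equilibrium should lie on 16. C8 is held or corrected in the same way, and the equatorial C9 ether is poorly aligned for β-elimination.

Step 11
Reactants: 16 6β-isobutyrate
Product: 17 8β-hydroxy-6β-(2-methylpropanoyloxy) ketone (desilylated 16)
Conditions: HF·pyridine, pyridine, THF, 0 °C → rt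
Reagents that add atoms: none
Why: Fluoride cleavage of the secondary silyl ether under buffered, slightly acidic conditions, which avoid acyl migration and β-elimination in the α-hydroxy ketone.

Step 12
Reactants: 17 8β-hydroxy-6β-(2-methylpropanoyloxy) ketone
Product: 19 butenolide (C7=C11, 12,8β-olide; 6β-isobutyrate, 9α-ether, 5β-isopropenyl, 10α-vinyl), via phosphoranylidene acetate 18 (not isolated)
Conditions: Ph3P=C=C=O, toluene, 90 °C
Reagents that add atoms: (triphenylphosphoranylidene)ketene, O=C=C=P(c1ccccc1)(c1ccccc1)c1ccccc1
Why: The hydroxyl adds to the cumulated ylide to give the ester-stabilised phosphorane, which undergoes intramolecular Wittig olefination with the adjacent C7 ketone (five-membered ring closure) under neutral conditions; C8 keeps its configuration.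

Step 13
Reactants: 19 butenolide
Product: 20 saturated cis-fused lactone (7αH, 8αH; C11 methylene)
Conditions: Cu(OAc)2 (5 mol%), 1,2-bis(diphenylphosphino)benzene (5 mol%), (EtO)2MeSiH, t-BuOH, toluene, rt
Reagents that add atoms: none
Why: Copper hydride conjugate reduction (1,4-hydrocupration, then protonation by tert-butanol) is selective for the unsaturated lactone over the isolated terminal alkenes and the ester. Hydride is expected on the α face of C7 because the planar butenolide locks the chair in which the C5 isopropenyl group is axial over the β face; this gives the cis-fused lactone.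

Step 14
Reactants: 20 saturated cis-fused lactone
Product: 22 11α-methyl lactone (11βH; methyl on the face of H7 and H8), via lithium enolate 21 (not isolated)
Conditions: LiN(SiMe3)2 (1.05 equiv), THF, −78 °C; MeI, DMPU, −78 → −40 °C
Reagents that add atoms: iodomethane, CI
Why: Alkylation of the lactone enolate: the lactone methylene is several pKa units more acidic than the hindered isobutyrate methine, and methyl iodide enters on the convex face of the cis-fused bicycle, giving the 11α-methyl group, which is also the thermodynamically preferred epimer.

Step 15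
Reactants: 22 11α-methyl lactone
Product: 24 enal (C5 arm = 3-oxoprop-1-en-2-yl; 9α-(4-methoxybenzyl) ether retained), via allylic alcohol 23 (not isolated)
Conditions: SeO2 (cat.), t-BuOOH, CH2Cl2, rt; filtered, then MnO2, CH2Cl2, rt
Reagents that add atoms: tert-butyl hydroperoxide, CC(C)(C)OO; selenium dioxide, O=[Se]=O (oxygen carrier)
Why: Selenium dioxide allylic oxidation (ene reaction, then [2,3]-sigmatropic shift) attacks the methyl group of the 1,1-disubstituted alkene in preference to the tertiary C5–H, and the vinyl group has no allylic hydrogen. MnO2 then oxidises only the allylic alcohol to the α-methylene aldehyde.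

Step 16
Reactants: 24 enal 4-methoxybenzyl ether
Product: 25 (3R,3aS,4S,5R,6S,7S,7aS)-6-ethenyl-7-hydroxy-3,6-dimethyl-2-oxo-5-(3-oxoprop-1-en-2-yl)octahydro-1-benzofuran-4-yl 2-methylpropanoate (target)
Conditions: DDQ, CH2Cl2/pH 7 buffer, 0 °C → rt
Reagents that add atoms: none
Why: Oxidative cleavage of the 4-methoxybenzyl ether by DDQ (hydride abstraction, then hydrolysis of the oxocarbenium ion) under buffered conditions frees the C9 hydroxyl without touching the enal, the esters or the alkenes.

## Compound list

1 | (E)-4-methoxybut-3-en-2-one | CO/C=C/C(C)=O | starting material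
2 | 4-methoxybenzyl alcohol | COc1ccc(CO)cc1 | starting material
3 | (E)-4-[(4-methoxybenzyl)oxy]but-3-en-2-one | CC(=O)/C=C/OCc1ccc(OC)cc1 | intermediate
4 | (E)-1-[(4-methoxybenzyl)oxy]-3-(tert-butyldimethylsilyloxy)buta-1,3-diene | C=C(O[Si](C)(C)C(C)(C)C)/C=C/OCc1ccc(OC)cc1 | intermediate
5 | ethyl (E)-3-methyl-4-oxobut-2-enoate | CCOC(=O)/C=C(\C)C=O | starting material
6 | ethyl 2-formyl-3-[(4-methoxybenzyl)oxy]-2-methyl-5-(tert-butyldimethylsilyloxy)cyclohex-4-ene-1-carboxylate (5β-CO2Et, 9α-ether, 10α-CHO, 10β-CH3) | O=C[C@]1(C)[C@H](OCc2ccc(OC)cc2)C=C(O[Si](C)(C)C(C)(C)C)C[C@H]1C(=O)OCC | intermediate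
7 | ethyl 2-ethenyl-3-[(4-methoxybenzyl)oxy]-2-methyl-5-(tert-butyldimethylsilyloxy)cyclohex-4-ene-1-carboxylate (10α-vinyl) | C=C[C@]1(C)[C@H](OCc2ccc(OC)cc2)C=C(O[Si](C)(C)C(C)(C)C)C[C@H]1C(=O)OCC | intermediate
8 | N-methoxy-N-methylamide corresponding to ester 7 | C=C[C@]1(C)[C@H](OCc2ccc(OC)cc2)C=C(O[Si](C)(C)C(C)(C)C)C[C@H]1C(=O)N(C)OC | intermediate
9 | 1-{2-ethenyl-3-[(4-methoxybenzyl)oxy]-2-methyl-5-(tert-butyldimethylsilyloxy)cyclohex-4-en-1-yl}ethan-1-one (5β-acetyl) | C=C[C@]1(C)[C@H](OCc2ccc(OC)cc2)C=C(O[Si](C)(C)C(C)(C)C)C[C@H]1C(C)=O | intermediate
10 | tert-butyl({4-ethenyl-3-[(4-methoxybenzyl)oxy]-4-methyl-5-(prop-1-en-2-yl)cyclohex-1-en-1-yl}oxy)dimethylsilane (5β-isopropenyl, 9α-ether, 10α-vinyl) | C=C[C@]1(C)[C@H](OCc2ccc(OC)cc2)C=C(O[Si](C)(C)C(C)(C)C)C[C@H]1C(C)=C | intermediate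
11 | 7β,8β-epoxide of 10 (silyloxy oxirane, silyloxy group α at C7) | C=C[C@]1(C)[C@H](OCc3ccc(OC)cc3)[C@H]2O[C@@]2(O[Si](C)(C)C(C)(C)C)C[C@H]1C(C)=C | intermediate
12 | 2-(tert-butyldimethylsilyloxy)-4-ethenyl-3-[(4-methoxybenzyl)oxy]-4-methyl-5-(prop-1-en-2-yl)cyclohexan-1-one (C7 ketone, 8β-OSi, 9α-ether) | C=C[C@]1(C)[C@H](OCc2ccc(OC)cc2)[C@@H](O[Si](C)(C)C(C)(C)C)C(=O)C[C@H]1C(C)=C | intermediate
13 | potassium C6(7)-enolate of 12 | C=C[C@]1(C)[C@H](OCc2ccc(OC)cc2)[C@@H](O[Si](C)(C)C(C)(C)C)C([O-])=C[C@H]1C(C)=C.[K+] | intermediate
14 | 6α-hydroxy derivative of 12 (6α-OH, 8β-OSi, C7 ketone) | C=C[C@]1(C)[C@H](OCc2ccc(OC)cc2)[C@@H](O[Si](C)(C)C(C)(C)C)C(=O)[C@H](O)[C@H]1C(C)=C | intermediate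
15 | 6α-(2-methylpropanoyloxy) derivative (6α-ester, 8β-OSi, C7 ketone) | C=C[C@]1(C)[C@H](OCc2ccc(OC)cc2)[C@@H](O[Si](C)(C)C(C)(C)C)C(=O)[C@H](OC(=O)C(C)C)[C@H]1C(C)=C | intermediate
16 | 6β-(2-methylpropanoyloxy) derivative (C6 epimer of 15) | C=C[C@]1(C)[C@H](OCc2ccc(OC)cc2)[C@@H](O[Si](C)(C)C(C)(C)C)C(=O)[C@@H](OC(=O)C(C)C)[C@H]1C(C)=C | intermediate
17 | 8β-hydroxy-6β-(2-methylpropanoyloxy) ketone (5β-isopropenyl, 9α-ether, 10α-vinyl) | C=C[C@]1(C)[C@H](OCc2ccc(OC)cc2)[C@@H](O)C(=O)[C@@H](OC(=O)C(C)C)[C@H]1C(C)=C | intermediate
18 | C8 (triphenylphosphoranylidene)acetate of 17 | C=C[C@]1(C)[C@H](OCc2ccc(OC)cc2)[C@@H](OC(=O)C=P(c3ccccc3)(c4ccccc4)c5ccccc5)C(=O)[C@@H](OC(=O)C(C)C)[C@H]1C(C)=C | intermediate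
19 | butenolide: C7=C11 unsaturated 12,8β-lactone with 6β-isobutyrate, 9α-(4-methoxybenzyl) ether, 5β-isopropenyl, 10α-vinyl | C=C[C@]1(C)[C@H](OCc3ccc(OC)cc3)[C@H]2OC(=O)C=C2[C@@H](OC(=O)C(C)C)[C@H]1C(C)=C | intermediate
20 | cis-fused saturated lactone (7αH, 8αH, C11 methylene), otherwise as 19 | C=C[C@]1(C)[C@H](OCc3ccc(OC)cc3)[C@H]2OC(=O)C[C@H]2[C@@H](OC(=O)C(C)C)[C@H]1C(C)=C | intermediate
21 | lithium enolate of lactone 20 | C=C[C@]1(C)[C@H](OCc3ccc(OC)cc3)[C@H]2OC([O-])=C[C@H]2[C@@H](OC(=O)C(C)C)[C@H]1C(C)=C.[Li+] | intermediate
22 | 11α-methyl lactone (11βH), 6β-isobutyrate, 9α-(4-methoxybenzyl) ether, 5β-isopropenyl | C=C[C@]1(C)[C@H](OCc3ccc(OC)cc3)[C@H]2OC(=O)[C@H](C)[C@H]2[C@@H](OC(=O)C(C)C)[C@H]1C(C)=C | intermediate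
23 | allylic alcohol: C5 arm = 3-hydroxyprop-1-en-2-yl, otherwise as 22 | C=C[C@]1(C)[C@H](OCc3ccc(OC)cc3)[C@H]2OC(=O)[C@H](C)[C@H]2[C@@H](OC(=O)C(C)C)[C@H]1C(=C)CO | intermediate
24 | enal: C5 arm = 3-oxoprop-1-en-2-yl, 9α-(4-methoxybenzyl) ether | C=C[C@]1(C)[C@H](OCc3ccc(OC)cc3)[C@H]2OC(=O)[C@H](C)[C@H]2[C@@H](OC(=O)C(C)C)[C@H]1C(=C)C=O | intermediate
25 | (3R,3aS,4S,5R,6S,7S,7aS)-6-ethenyl-7-hydroxy-3,6-dimethyl-2-oxo-5-(3-oxoprop-1-en-2-yl)octahydro-1-benzofuran-4-yl 2-methylpropanoate | C=C[C@]1(C)[C@H](O)[C@H]2OC(=O)[C@H](C)[C@H]2[C@@H](OC(=O)C(C)C)[C@H]1C(=C)C=O | target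

## Step count and least certain steps

Total step count: 16. Longest linear sequence: 16 steps (1 → 25); 5 enters as purchased.

**Step 3 (key step, labelled as a proposed new method).** The most likely failure is insufficient face selection: the alkoxy diene needs a higher temperature than the amino dienes for which the diol is proven, so the uncatalysed pathway can compete. Lesser risks are erosion of endo selectivity (the ester also seeks the endo position) and addition of the diene to the activated formyl C=O. Fallback with known chemistry: 4 and 5 are combined without catalyst in toluene at 40–60 °C, the known thermal cycloaddition of this diene class, giving 6 together with the enantiomeric cycloadduct F1. Methylenation as in step 4 gives 7 together with the enantiomeric vinyl ester F2, and 7 is separated from F2 by preparative chromatography on a chiral stationary phase (amylose tris(3,5-dimethylphenylcarbamate)). The fallback sets out from 4 and 5 and rejoins the route at 7.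

**Step 13.** Hydride delivery may be slow or take the wrong face, because C7 is fully substituted and flanked by two oxygenated carbons, and attack on the β face would give the trans-fused lactone. Fallback: the face is chosen by the reagent instead of the substrate. 19 is reduced with the same copper source and silane but with an enantiopure bisphosphine, 5,5′-bis[bis(3,5-di-tert-butyl-4-methoxyphenyl)phosphino]-4,4′-bi-1,3-benzodioxole, in the antipode matched to α-face delivery. This fallback sets out from 19, returns at 20 and makes no new compound (F0).

**Step 14.** The amide base may deprotonate the isobutyrate methine, or the lactone enolate may attack the neighbouring ester (acyl transfer from O6 to C11). Fallback: the enolate is generated regiospecifically by reduction instead of deprotonation. 19 is reduced with Cu(OAc)2, 1,2-bis(diphenylphosphino)benzene and Et3SiH in toluene without alcohol to give the triethylsilyl ketene acetal F3, which is methylated with MeI and Bu4N[Ph3SiF2] in THF at −78 → 0 °C. The fallback sets out from 19 and returns at 22.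

**Step 10.** β-Elimination of 4-methoxybenzyl alcohol through the C8 enolate may compete, or the equilibrium may be less one-sided than the conformational argument predicts, since equatorial α-oxygens suffer dipole repulsion with the carbonyl. Fallback: inversion instead of equilibration. 14 is converted with Tf2O and pyridine (CH2Cl2, −40 °C) into the 6α-triflate F4, which is displaced with cesium 2-methylpropanoate and 18-crown-6 in toluene with inversion. The fallback sets out from 14 and returns at 16.

**Step 15.** Positional selectivity may be incomplete (attack at C5–H) or the oxidation may run on to the acid. Fallback: halogenation–oxidation instead of direct oxygenation. 22 undergoes ene-type allylic chlorination (N-chlorosuccinimide, cat. PhSeCl, CH2Cl2) to the allylic chloride F5, which is oxidised with 4-methylmorpholine N-oxide in MeCN to the aldehyde. The fallback sets out from 22 and returns at 24.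

## Further compounds

F1 | step 3 | enantiomer of cycloadduct 6 | O=C[C@@]1(C)[C@@H](OCc2ccc(OC)cc2)C=C(O[Si](C)(C)C(C)(C)C)C[C@@H]1C(=O)OCC
F2 | step 3 | enantiomer of vinyl ester 7 | C=C[C@@]1(C)[C@@H](OCc2ccc(OC)cc2)C=C(O[Si](C)(C)C(C)(C)C)C[C@@H]1C(=O)OCC
F0 | step 13 | none | none
F3 | step 14 | triethylsilyl ketene acetal of lactone 20 | C=C[C@]1(C)[C@H](OCc3ccc(OC)cc3)[C@H]2OC(O[Si](CC)(CC)CC)=C[C@H]2[C@@H](OC(=O)C(C)C)[C@H]1C(C)=C
F4 | step 10 | 6α-trifluoromethanesulfonate of ketol 14 | C=C[C@]1(C)[C@H](OCc2ccc(OC)cc2)[C@@H](O[Si](C)(C)C(C)(C)C)C(=O)[C@H](OS(=O)(=O)C(F)(F)F)[C@H]1C(C)=C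
F5 | step 15 | allylic chloride (C5 arm = 3-chloroprop-1-en-2-yl), otherwise as 22 | C=C[C@]1(C)[C@H](OCc3ccc(OC)cc3)[C@H]2OC(=O)[C@H](C)[C@H]2[C@@H](OC(=O)C(C)C)[C@H]1C(=C)CCl
A1 | alternative 1 | 6β-hydroxy-9α-(tert-butyldimethylsilyloxy) cis-fused 11-methyl lactone with 5β-isopropenyl and 10α-vinyl | C=C[C@]1(C)[C@H](O[Si](C)(C)C(C)(C)C)[C@H]2OC(=O)[C@H](C)[C@H]2[C@@H](O)[C@H]1C(C)=C
A2 | alternative 1 | open-chain aldehyde: 2-isopropenyl-3-methyl-3-vinyl-4-(tert-butyldimethylsilyloxy)-4-(4-methyl-5-oxo-2,5-dihydrofuran-2-yl)butanal | O=C[C@@H](C(C)=C)[C@](C)(C=C)[C@H](O[Si](C)(C)C(C)(C)C)[C@H]1OC(=O)C(C)=C1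
A3 | alternative 2 | 1-tert-butyl 6-ethyl 1-methyl-2-oxocyclohex-3-ene-1,6-dicarboxylate (esters trans) | CC(C)(C)OC(=O)[C@]1(C)C(=O)C=CC[C@H]1C(=O)OCC
A4 | alternative 2 | tert-butyl 2-methyl-3-oxobutanoate | CC(=O)C(C)C(=O)OC(C)(C)C
A5 | alternative 2 | ethyl (E)-4-oxobut-2-enoate | CCOC(=O)/C=C/C=O
A6 | alternative 3 | methyl 2-[6-(4-methoxybenzyloxy)-4-methyl-5-(2-methyl-1,3-dioxolan-2-yl)-4-vinylcyclohex-2-en-1-yl]propanoate | C=C[C@]1(C)C=C[C@@H]([C@@H](C)C(=O)OC)[C@@H](OCc2ccc(OC)cc2)[C@H]1C3(C)OCCO3
A7 | alternative 3 | methyl 4-(4-methoxybenzyloxy)-2,6-dimethyl-5-(2-methyl-1,3-dioxolan-2-yl)-3,6-divinyloct-7-enoate | C=CC(C)(C=C)[C@H](C1(C)OCCO1)[C@H](OCc2ccc(OC)cc2)[C@@H](C=C)[C@@H](C)C(=O)OC
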